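**Retrosynthetic overview**

- The strategy rests on C2 of ring C: an unsubstituted CH2 held between O1 and the C3 methine. It is disconnected as carbon monoxide, inserted between the ring-A phenol oxygen and C3 of an (E)-2-hydroxystilbene (14) that already contains C4a–C4=C3–C1'.
- Ring C is the only ring made. It is closed first as the 3-aryl-dihydrocoumarin 16 (C2–C3 and C2–O1 bonds, C3 stereocentre), then reduced to the phenol alcohol 18 and re-closed as the chroman by Mitsunobu etherification.
- Stilbene 14 comes from a Wittig reaction of the ring-A (2-hydroxybenzyl)phosphonium salt 4 with the ring-B aldehyde 11, followed by Z to E isomerisation.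
- Ring A: 2,4-dihydroxy-6-methoxybenzaldehyde, selective 4-O-silylation, reduction, PPh3·HBr. Ring B: 2-hydroxy-4-methoxybenzaldehyde, 1,1-dimethylpropargyl ether, semi-hydrogenation, aromatic Claisen rearrangement to place the prenyl group at C3', silylation.
- The 7-O and 2'-O silyl ethers (TIPS) stay on to the end; the 2'-O-silyl group also keeps the ring-B phenol from acting as acyl acceptor, and fluoride removes both without touching the prenyl group.

Key step: step 10

Assumption: the sense of induction of the chiral bisphosphine in step 10 cannot be derived in advance, so both antipodes are to be run and the one giving (3R) used; locants follow the isoflavan skeleton (O1, C2–C4, C4a–C8a; C1'–C6' for ring B).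

**Route**

Step 1
Reactants: 1 2,4-dihydroxy-6-methoxybenzaldehyde
Product: 2 2-hydroxy-6-methoxy-4-(triisopropylsilyloxy)benzaldehyde
Conditions: TIPSCl (1.05 equiv), imidazole, CH2Cl2, 0 °C
Reagents that add atoms: chlorotriisopropylsilane (TIPSCl), CC(C)[Si](Cl)(C(C)C)C(C)C
Why: Silyl ether formation on a phenol, in which the 4-OH is the more acidic and unhindered hydroxyl while the 2-OH is tied up in a hydrogen bond to the aldehyde, so one equivalent of silyl chloride should take the 4-position only.

Step 2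
Reactants: 2 2-hydroxy-6-methoxy-4-(triisopropylsilyloxy)benzaldehyde
Product: 3 2-(hydroxymethyl)-3-methoxy-5-(triisopropylsilyloxy)phenol
Conditions: NaBH4, THF/MeOH, 0 °C; pH 7 buffer work-up
Reagents that add atoms: none
Why: Borohydride reduction of an aryl aldehyde, with a cold neutral work-up so that the electron-rich 2-hydroxybenzyl alcohol does not ionise.

Step 3
Reactants: 3 2-(hydroxymethyl)-3-methoxy-5-(triisopropylsilyloxy)phenol
Product: 4 [2-hydroxy-6-methoxy-4-(triisopropylsilyloxy)benzyl]triphenylphosphonium bromide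
Conditions: PPh3·HBr, MeCN, 50 °C
Reagents that add atoms: triphenylphosphine hydrobromide, [Br-].[PH+](c1ccccc1)(c1ccccc1)c1ccccc1
Why: Phosphonium salt formation from an activated benzylic alcohol by acid-promoted SN1-type substitution with PPh3, the standard entry to (2-hydroxybenzyl)triphenylphosphonium salts.

Step 4
Reactants: 5 2-hydroxy-4-methoxybenzaldehyde; 6 3-chloro-3-methylbut-1-yne
Product: 7 4-methoxy-2-(2-methylbut-3-yn-2-yloxy)benzaldehyde
Conditions: DBU, CuCl2·2H2O (1 mol %), MeCN, 0 °C to rt
Reagents that add atoms: none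
Why: Copper-catalysed O-alkylation of a phenol with a tertiary propargylic chloride, which proceeds at low temperature even on the hydrogen-bonded salicylaldehyde hydroxyl.

Step 5
Reactants: 7 4-methoxy-2-(2-methylbut-3-yn-2-yloxy)benzaldehyde
Product: 8 4-methoxy-2-(2-methylbut-3-en-2-yloxy)benzaldehyde
Conditions: H2 (1 atm), Lindlar catalyst (Pd/CaCO3, Pb(OAc)2-poisoned), quinoline, EtOAc, rt
Reagents that add atoms: none
Why: Lindlar semi-hydrogenation of the terminal alkyne to the alkene, which leaves the aldehyde and the aryl ether untouched.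

Step 6
Reactants: 8 4-methoxy-2-(2-methylbut-3-en-2-yloxy)benzaldehyde
Product: 10 2-hydroxy-4-methoxy-3-(3-methylbut-2-en-1-yl)benzaldehyde, via Claisen dienone 9 (not isolated)
Conditions: N,N-diethylaniline, 140 °C
Reagents that add atoms: none
Why: Aromatic Claisen rearrangement ([3,3]-sigmatropic shift) of the 1,1-dimethylallyl aryl ether into the only free ortho position, which turns the reverse-prenyl ether into the C-prenyl group and re-aromatises by tautomerisation of dienone 9.

Step 7
Reactants: 10 2-hydroxy-4-methoxy-3-(3-methylbut-2-en-1-yl)benzaldehyde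
Product: 11 4-methoxy-3-(3-methylbut-2-en-1-yl)-2-(triisopropylsilyloxy)benzaldehyde
Conditions: TIPSOTf, 2,6-lutidine, CH2Cl2, 0 °C to rt
Reagents that add atoms: triisopropylsilyl trifluoromethanesulfonate (TIPSOTf), CC(C)[Si](OS(=O)(=O)C(F)(F)F)(C(C)C)C(C)C
Why: Silyl ether formation with the silyl triflate, chosen because this phenol is hydrogen-bonded to the aldehyde and flanked by two ortho substituents.

Step 8
Reactants: 4 [2-hydroxy-6-methoxy-4-(triisopropylsilyloxy)benzyl]triphenylphosphonium bromide; 11 4-methoxy-3-(3-methylbut-2-en-1-yl)-2-(triisopropylsilyloxy)benzaldehyde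
Product: 13 2-hydroxystilbene (ring A 2-OH/4-OTIPS/6-OMe; ring B 2'-OTIPS/3'-prenyl/4'-OMe; E/Z mixture), via phenoxide ylide 12 (not isolated)
Conditions: NaHMDS (2.1 equiv) added to 4 and 11, THF, −78 °C to rt; aq. NH4Cl
Reagents that add atoms: none
Why: Wittig olefination of a semi-stabilised benzylic ylide with a non-enolisable aryl aldehyde, in which two equivalents of base generate phenoxide ylide 12 in the presence of 11 so that it is trapped as it forms, an E/Z mixture being expected.

Step 9
Reactants: 13 2-hydroxystilbene (E/Z mixture)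
Product: 14 (E)-2-hydroxystilbene: 3-methoxy-2-{(E)-2-[4-methoxy-3-(3-methylbut-2-en-1-yl)-2-(triisopropylsilyloxy)phenyl]ethenyl}-5-(triisopropylsilyloxy)phenol
Conditions: PhSSPh (10 mol %), THF, reflux, ambient light
Reagents that add atoms: none
Why: Thiyl-radical-catalysed Z to E isomerisation of a stilbene by reversible addition of PhS radical to the disubstituted alkene, which should converge the mixture on the more stable E isomer and leave the constitution of the prenyl alkene unchanged.

Step 10
Reactants: 14 (E)-2-hydroxystilbene; 15 carbon monoxide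
Product: 16 (3R)-5-methoxy-3-[4-methoxy-3-(3-methylbut-2-en-1-yl)-2-(triisopropylsilyloxy)phenyl]-7-(triisopropylsilyloxy)-3,4-dihydro-2H-chromen-2-one
Conditions: Pd(OAc)2 (5 mol %), (S,S)-BDPP or its antipode (6 mol %), PivOH (20 mol %), CO (30 bar), toluene, 80 °C
Reagents that add atoms: none
Why: Proposed new method: a palladium hydride (Pd(OAc)2 is reduced under CO to zerovalent palladium and reprotonated by PivOH or the phenol) adds syn across C3=C4 of 14 with H to C4 and Pd to C3, CO (15) inserts into the Pd–C3 bond with retention (C2–C3 bond), and the ring-A phenol oxygen displaces palladium from the acyl carbon (C2–O1 bond), which returns the hydride. The closest known reactions are the palladium-catalysed asymmetric cyclocarbonylation of 2-vinylphenols and 2-allylphenols to benzo-fused lactones and the branch-selective asymmetric hydroaryloxycarbonylation of styrenes; a 1,2-diarylethene, in which both alkene carbons are benzylic, lies outside their scope. Ring C closes as the lactone by 6-exo-trig acyl substitution of O1 on the acylpalladium carbon. C3 is the only new stereocentre and is set by the chiral bisphosphine on palladium, which selects the alkene face for H/Pd addition and, because hydropalladation is reversible, the alkylpalladium diastereomer that goes on to insert CO. The step needs palladium at C3 and not C4: ring B offers its unsubstituted C6' for an η3-benzyl palladium at C3, whereas ring A carries substituents at both ortho positions (OH and OMe), is twisted out of the alkene plane, and a C4 acyl could close only to the five-membered benzofuranone. It also needs the stilbene to react before the prenyl alkene (trisubstituted, unconjugated, slow to hydropalladate) and ring A, not ring B, to accept the acyl group (the 2'-oxygen is blocked as its silyl ether), and the weak acid is chosen so that the electron-rich stilbene is not protonated.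

Step 11
Reactants: 16 (3R)-3-aryl-3,4-dihydrocoumarin bis-silyl ether
Product: 18 2-{(2R)-3-hydroxy-2-[4-methoxy-3-(3-methylbut-2-en-1-yl)-2-(triisopropylsilyloxy)phenyl]propyl}-3-methoxy-5-(triisopropylsilyloxy)phenol, via hydroxy aldehyde 17 (not isolated)
Conditions: LiBH4 (excess), THF, −20 to 0 °C, on crude 16
Reagents that add atoms: none
Why: Hydride reduction of an aryl ester (lactone) to the phenol and the primary alcohol, in which the activated aryl ester reacts at low temperature and aldehyde 17 should be consumed by excess borohydride before it can enolise, so that the C3 configuration is kept.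

Step 12
Reactants: 18 (2R)-phenol alcohol
Product: 19 (3R)-5-methoxy-3-[4-methoxy-3-(3-methylbut-2-en-1-yl)-2-(triisopropylsilyloxy)phenyl]-7-(triisopropylsilyloxy)-3,4-dihydro-2H-chromene
Conditions: PPh3, DIAD, THF, 0 °C to rt
Reagents that add atoms: none
Why: Intramolecular Mitsunobu etherification (6-exo-tet SN2 at the primary carbon by the ring-A phenol), the established closure of isoflavans from such phenol alcohols, which does not involve the C3 stereocentre.

Step 13
Reactants: 19 (3R)-isoflavan bis-silyl ether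
Product: 20 (3R)-3-[2-hydroxy-4-methoxy-3-(3-methylbut-2-en-1-yl)phenyl]-5-methoxy-3,4-dihydro-2H-chromen-7-ol (CNP0119532.1)
Conditions: Bu4NF, AcOH, THF, 0 °C to rt
Reagents that add atoms: none
Why: Fluoride cleavage of both aryl silyl ethers, buffered with AcOH so that the electron-rich phenols and the ortho-prenyl phenol see neither strong base nor acid.

**Compound list**

1 | 2,4-dihydroxy-6-methoxybenzaldehyde | COc1cc(O)cc(O)c1C=O | starting material
2 | 2-hydroxy-6-methoxy-4-(triisopropylsilyloxy)benzaldehyde | COc1cc(O[Si](C(C)C)(C(C)C)C(C)C)cc(O)c1C=O | intermediate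
3 | 2-(hydroxymethyl)-3-methoxy-5-(triisopropylsilyloxy)phenol | COc1cc(O[Si](C(C)C)(C(C)C)C(C)C)cc(O)c1CO | intermediate
4 | [2-hydroxy-6-methoxy-4-(triisopropylsilyloxy)benzyl]triphenylphosphonium bromide | COc1cc(O[Si](C(C)C)(C(C)C)C(C)C)cc(O)c1C[P+](c1ccccc1)(c1ccccc1)c1ccccc1.[Br-] | intermediate
5 | 2-hydroxy-4-methoxybenzaldehyde | COc1ccc(C=O)c(O)c1 | starting material
6 | 3-chloro-3-methylbut-1-yne | CC(C)(Cl)C#C | starting material
7 | 4-methoxy-2-(2-methylbut-3-yn-2-yloxy)benzaldehyde | COc1ccc(C=O)c(OC(C)(C)C#C)c1 | intermediate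
8 | 4-methoxy-2-(2-methylbut-3-en-2-yloxy)benzaldehyde | COc1ccc(C=O)c(OC(C)(C)C=C)c1 | intermediate
9 | 4-methoxy-5-(3-methylbut-2-en-1-yl)-6-oxocyclohexa-1,3-diene-1-carbaldehyde (Claisen dienone, racemic, not isolated) | COC1=CC=C(C=O)C(=O)C1CC=C(C)C | intermediate
10 | 2-hydroxy-4-methoxy-3-(3-methylbut-2-en-1-yl)benzaldehyde | COc1ccc(C=O)c(O)c1CC=C(C)C | intermediate
11 | 4-methoxy-3-(3-methylbut-2-en-1-yl)-2-(triisopropylsilyloxy)benzaldehyde | COc1ccc(C=O)c(O[Si](C(C)C)(C(C)C)C(C)C)c1CC=C(C)C | intermediate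
12 | sodium 3-methoxy-5-(triisopropylsilyloxy)-2-[(triphenylphosphoranylidene)methyl]phenoxide (phenoxide ylide, not isolated) | COc1cc(O[Si](C(C)C)(C(C)C)C(C)C)cc([O-])c1C=P(c1ccccc1)(c1ccccc1)c1ccccc1.[Na+] | intermediate
13 | 3-methoxy-2-{2-[4-methoxy-3-(3-methylbut-2-en-1-yl)-2-(triisopropylsilyloxy)phenyl]ethenyl}-5-(triisopropylsilyloxy)phenol (E/Z mixture) | COc1cc(O[Si](C(C)C)(C(C)C)C(C)C)cc(O)c1C=Cc1ccc(OC)c(CC=C(C)C)c1O[Si](C(C)C)(C(C)C)C(C)C | intermediate
14 | 3-methoxy-2-{(E)-2-[4-methoxy-3-(3-methylbut-2-en-1-yl)-2-(triisopropylsilyloxy)phenyl]ethenyl}-5-(triisopropylsilyloxy)phenol | COc1cc(O[Si](C(C)C)(C(C)C)C(C)C)cc(O)c1/C=C/c1ccc(OC)c(CC=C(C)C)c1O[Si](C(C)C)(C(C)C)C(C)C | intermediate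
15 | carbon monoxide | [C-]#[O+] | starting material
16 | (3R)-5-methoxy-3-[4-methoxy-3-(3-methylbut-2-en-1-yl)-2-(triisopropylsilyloxy)phenyl]-7-(triisopropylsilyloxy)-3,4-dihydro-2H-chromen-2-one | COc1cc(O[Si](C(C)C)(C(C)C)C(C)C)cc2c1C[C@H](c1ccc(OC)c(CC=C(C)C)c1O[Si](C(C)C)(C(C)C)C(C)C)C(=O)O2 | intermediate
17 | (2R)-3-[2-hydroxy-6-methoxy-4-(triisopropylsilyloxy)phenyl]-2-[4-methoxy-3-(3-methylbut-2-en-1-yl)-2-(triisopropylsilyloxy)phenyl]propanal (not isolated) | COc1cc(O[Si](C(C)C)(C(C)C)C(C)C)cc(O)c1C[C@H](c1ccc(OC)c(CC=C(C)C)c1O[Si](C(C)C)(C(C)C)C(C)C)C=O | intermediate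
18 | 2-{(2R)-3-hydroxy-2-[4-methoxy-3-(3-methylbut-2-en-1-yl)-2-(triisopropylsilyloxy)phenyl]propyl}-3-methoxy-5-(triisopropylsilyloxy)phenol | COc1cc(O[Si](C(C)C)(C(C)C)C(C)C)cc(O)c1C[C@H](c1ccc(OC)c(CC=C(C)C)c1O[Si](C(C)C)(C(C)C)C(C)C)CO | intermediate
19 | (3R)-5-methoxy-3-[4-methoxy-3-(3-methylbut-2-en-1-yl)-2-(triisopropylsilyloxy)phenyl]-7-(triisopropylsilyloxy)-3,4-dihydro-2H-chromene | COc1cc(O[Si](C(C)C)(C(C)C)C(C)C)cc2c1C[C@H](c1ccc(OC)c(CC=C(C)C)c1O[Si](C(C)C)(C(C)C)C(C)C)CO2 | intermediate
20 | (3R)-3-[2-hydroxy-4-methoxy-3-(3-methylbut-2-en-1-yl)phenyl]-5-methoxy-3,4-dihydro-2H-chromen-7-ol | COc1cc(O)cc2c1C[C@H](c1ccc(OC)c(CC=C(C)C)c1O)CO2 | target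

**Step count and risks**

Total steps: 13. Longest linear sequence: 10 steps (steps 4 to 13, from 5 and 6).

Steps most likely to fail:

1. Step 10 (new method). Several processes could defeat it:
   - carbonylation at C4, leading to the five-membered lactone, for example if the phenoxide binds palladium and directs it to C4;
   - poor facial selectivity;
   - acid- or palladium-induced attack of the phenol on the alkene;
   - slow hydropalladation of the hindered alkene;
   - loss of configuration of the enolisable lactone at 80 °C.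

   Hydrogen partial pressure and acid strength are the first variables to screen. The fallback abandons carbonylation and sets C3 by auxiliary-controlled alkylation, known chemistry with close precedent for isoflavans. It sets out from 11 and 2 and comes back at 18.
   - Aldehyde 11 is methylenated (Ph3PCH3Br, KOtBu) to 1-ethenyl-4-methoxy-3-prenyl-2-(triisopropylsilyloxy)benzene F1.
   - F1 is hydroborated at the styrene only (9-BBN, then NaBO3·4H2O) to the 2-arylethanol F2.
   - F2 is oxidised (TEMPO, PhI(OAc)2, MeCN/H2O) to the arylacetic acid F3.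
   - F3 is coupled (EDC, DMAP) with (R)-4-benzyloxazolidin-2-one to the N-arylacetyl oxazolidinone F4.
   - Separately, aldehyde 2 is O-allylated (allyl bromide, K2CO3, acetone) to 2-allyloxy-6-methoxy-4-(triisopropylsilyloxy)benzaldehyde F5, reduced (NaBH4) to the benzyl alcohol F6 and converted (CBr4, PPh3) into the benzyl bromide F7, which is used at once.
   - F4 is alkylated with F7 (NaHMDS, THF, −78 °C) on the face away from the auxiliary benzyl group to give the (2R)-2,3-diarylpropanoyl oxazolidinone F8.
   - LiBH4 removes the auxiliary to give the O-allyl (2R)-alcohol F9, and Pd(PPh3)4 with morpholine cleaves the allyl ether to give 18.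

2. Step 8. The phenoxide ylide may fragment (loss of PPh3 from the ortho-oxido benzyl unit) faster than it adds to the ortho-silyloxy aldehyde, giving low conversion. The fallback masks the phenol before ylide formation. It sets out from 4 and 11 and comes back at 13.
   - Salt 4 is silylated (TBSCl, imidazole, DMF) to the O-tert-butyldimethylsilyl phosphonium bromide F10.
   - An ordinary Wittig reaction of F10 with 11 (NaHMDS, 1 equiv, THF) gives the tris-silyl stilbene F11 as an E/Z mixture.
   - The aryl TBS ether, far more labile to methoxide than the two aryl TIPS ethers, is cleaved selectively (K2CO3, MeOH, 0 °C) to give 13.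

3. Step 3. Acid-induced ionisation of 3 may lead to self-alkylation of the phloroglucinol-type ring and partial desilylation in competition with capture by PPh3. The fallback moves the phosphorus to ring B, which also replaces steps 2, 8 and 9. It sets out from 11 and 2 and comes back at 14.
   - Aldehyde 11 is reduced (NaBH4, 0 °C, short reaction time) to the ring-B benzyl alcohol F12 and brominated (CBr4, PPh3) to the benzyl bromide F13.
   - F13 is quaternised with PBu3 (toluene, rt) to the tributylphosphonium bromide F14.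
   - F14 and aldehyde 2 are treated with NaHMDS (2.2 equiv, one equivalent being taken up by the phenol) in THF; trialkylphosphonium benzylic ylides are E-selective, so this should give 14 directly.

**Further compounds**

F1 | step 10 | 1-ethenyl-4-methoxy-3-(3-methylbut-2-en-1-yl)-2-(triisopropylsilyloxy)benzene | COc1ccc(C=C)c(O[Si](C(C)C)(C(C)C)C(C)C)c1CC=C(C)C
F2 | step 10 | 2-[4-methoxy-3-(3-methylbut-2-en-1-yl)-2-(triisopropylsilyloxy)phenyl]ethanol | COc1ccc(CCO)c(O[Si](C(C)C)(C(C)C)C(C)C)c1CC=C(C)C
F3 | step 10 | [4-methoxy-3-(3-methylbut-2-en-1-yl)-2-(triisopropylsilyloxy)phenyl]acetic acid | COc1ccc(CC(=O)O)c(O[Si](C(C)C)(C(C)C)C(C)C)c1CC=C(C)C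
F4 | step 10 | (4R)-4-benzyl-3-{[4-methoxy-3-(3-methylbut-2-en-1-yl)-2-(triisopropylsilyloxy)phenyl]acetyl}oxazolidin-2-one | COc1ccc(CC(=O)N2[C@H](Cc3ccccc3)COC2=O)c(O[Si](C(C)C)(C(C)C)C(C)C)c1CC=C(C)C
F5 | step 10 | 2-allyloxy-6-methoxy-4-(triisopropylsilyloxy)benzaldehyde | COc1cc(O[Si](C(C)C)(C(C)C)C(C)C)cc(OCC=C)c1C=O
F6 | step 10 | [2-allyloxy-6-methoxy-4-(triisopropylsilyloxy)phenyl]methanol | COc1cc(O[Si](C(C)C)(C(C)C)C(C)C)cc(OCC=C)c1CO
F7 | step 10 | 2-allyloxy-6-methoxy-4-(triisopropylsilyloxy)benzyl bromide | COc1cc(O[Si](C(C)C)(C(C)C)C(C)C)cc(OCC=C)c1CBr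
F8 | step 10 | (4R)-4-benzyl-3-{(2R)-3-[2-allyloxy-6-methoxy-4-(triisopropylsilyloxy)phenyl]-2-[4-methoxy-3-(3-methylbut-2-en-1-yl)-2-(triisopropylsilyloxy)phenyl]propanoyl}oxazolidin-2-one | COc1cc(O[Si](C(C)C)(C(C)C)C(C)C)cc(OCC=C)c1C[C@H](c1ccc(OC)c(CC=C(C)C)c1O[Si](C(C)C)(C(C)C)C(C)C)C(=O)N1[C@H](Cc2ccccc2)COC1=O
F9 | step 10 | (2R)-3-[2-allyloxy-6-methoxy-4-(triisopropylsilyloxy)phenyl]-2-[4-methoxy-3-(3-methylbut-2-en-1-yl)-2-(triisopropylsilyloxy)phenyl]propan-1-ol | COc1cc(O[Si](C(C)C)(C(C)C)C(C)C)cc(OCC=C)c1C[C@H](c1ccc(OC)c(CC=C(C)C)c1O[Si](C(C)C)(C(C)C)C(C)C)CO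
F10 | step 8 | [2-(tert-butyldimethylsilyloxy)-6-methoxy-4-(triisopropylsilyloxy)benzyl]triphenylphosphonium bromide | COc1cc(O[Si](C(C)C)(C(C)C)C(C)C)cc(O[Si](C)(C)C(C)(C)C)c1C[P+](c1ccccc1)(c1ccccc1)c1ccccc1.[Br-]
F11 | step 8 | tert-butyl(3-methoxy-2-{2-[4-methoxy-3-(3-methylbut-2-en-1-yl)-2-(triisopropylsilyloxy)phenyl]ethenyl}-5-(triisopropylsilyloxy)phenoxy)dimethylsilane (E/Z mixture) | COc1cc(O[Si](C(C)C)(C(C)C)C(C)C)cc(O[Si](C)(C)C(C)(C)C)c1C=Cc1ccc(OC)c(CC=C(C)C)c1O[Si](C(C)C)(C(C)C)C(C)C
F12 | step 3 | [4-methoxy-3-(3-methylbut-2-en-1-yl)-2-(triisopropylsilyloxy)phenyl]methanol | COc1ccc(CO)c(O[Si](C(C)C)(C(C)C)C(C)C)c1CC=C(C)C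
F13 | step 3 | 4-methoxy-3-(3-methylbut-2-en-1-yl)-2-(triisopropylsilyloxy)benzyl bromide | COc1ccc(CBr)c(O[Si](C(C)C)(C(C)C)C(C)C)c1CC=C(C)C
F14 | step 3 | tributyl[4-methoxy-3-(3-methylbut-2-en-1-yl)-2-(triisopropylsilyloxy)benzyl]phosphonium bromide | COc1ccc(C[P+](CCCC)(CCCC)CCCC)c(O[Si](C(C)C)(C(C)C)C(C)C)c1CC=C(C)C.[Br-]
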